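You are asked about late times, 20 h, but the elm run of this same flask stops at 8.00 h, so its rate has to be carried forward.

- elm: substrate 2.2 M; reagent 2.31 M; initiator 22 mM; the very flask that is asked about, followed so far
- flask: substrate 2.2 M; reagent 2.31 M; initiator 22 mM; time 20 h

elm run (percent of the substrate charged)

| time / h | substrate / % | target / % |
|---|---|---|
| 1.50 | 92.0 | 4.6 |
| 3.00 | 86.9 | 10.7 |
| 5.00 | 82.4 | 16.9 |
| 6.00 | 77.8 | 16.3 |
| 8.00 | 72.9 | 18.9 |

(readings scatter by 1 percentage point)

1. at 20 h, what has stopped the reaction, if anything has (it is still moving / forward and back rates have come level / the reagent has run out first / all of the substrate has reacted)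
2. conversion of substrate at 20 h
3. amount of target at 20 h, in percent of the substrate charged

- the numbers in the tables scatter with a standard deviation of 1 percentage point
- the reaction counts as stopped when no species that holds the substrate changes by six tenths of a point or more over the second half of the time

Read the flask as a progress curve in molar rates. Over the first 3.00 h substrate goes at 0.0961 M h⁻¹, and from there to 8.00 h it goes more slowly, at 0.0616 M h⁻¹, a factor of 0.641 across 4.00 h between the window middles. Suppose each substrate lost takes one reagent. Then c_reagent, taken at the window middles, accounts for a factor of 0.862. The rest, 0.744, is a lump for whatever else sags, initiator perhaps, and c_substrate too, since this run cannot separate them. It is a loose reading, with 1 percentage point of scatter on every point.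

The middle of the stretch from 8.00 h to 20 h lies 2.12 such intervals past the late window, so the lump compounds to 0.533. Freeze c_reagent at its 8.00 h value, a further factor of 0.918, and the rate over that stretch is 0.0301 M h⁻¹. Add what had gone by 8.00 h and you have the draw, the molar amount of substrate gone by 20 h: 0.958 M. That is 43.5% conversion, with the flask still moving.

The forecast, reasoning “That fits a slow loss of initiator and of reagent”, says it is still moving, with conversion 48% (39% to 58%) and target 24% (15% to 34%).

The flask gives it is still moving, conversion 47.1% and target 24.6%.

    initiator → 2 initiating radical (k = 0.0523 h⁻¹)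
    2 first chain carrier → ended chains A (k = 2.00 × 10⁷ M⁻¹ s⁻¹)
    substrate → decomposition product (k = 1.86 × 10⁻⁴ h⁻¹)
    substrate + second chain carrier → by-product + first chain carrier (k = 3.03 × 10⁶ M⁻¹ h⁻¹)
    substrate + initiating radical → capped initiator + first chain carrier (k = 20100 M⁻¹ s⁻¹)
    target ⇌ isomer of the product (K = 1.60, k = 0.0813 h⁻¹)
    2 second chain carrier → ended chains B (k = 3.40 × 10⁶ M⁻¹ s⁻¹)
    reagent + first chain carrier → target + second chain carrier (k = 1.66 × 10⁶ M⁻¹ h⁻¹)
    first chain carrier → ended carrier (k = 80600 h⁻¹)

The flask's own draw is 1.04 M, against the 0.958 M you reckoned. Now take the neighbour, with 1.3 M of substrate and the other charges as before, and keep the draw in molar terms: 1.04 M out of 1.3 M is 80.0% conversion, and your reckoned 0.958 M gives 73.7%. That neighbour stands at 78.9%, a draw of 1.03 M, so between these two flasks the draw looks zero-order in substrate. Its reagent at 20 h is 56.9% of charge, and the flask's is 56.7%.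

The earlier runs and the new flask were generated by integration for substances that don't exist.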